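(The numbers of this flask are made up; no experiment stands behind them.)

Two things are asked of these flasks: how much target stands at the end of each, as a fraction of the substrate charged, and which way that fraction moves along the row.

    gas phase ⇌ dissolved gas, rate k1*(csat - [dissolved gas]) (k1 = 0.40 s⁻¹, csat = 2.5 mM)
    substrate + dissolved gas + catalyst → catalyst + target (k2 = 7.0 × 10⁵ L² mol⁻² s⁻¹)
    substrate + target ⇌ idle adduct, settled at all times (K3 = 41 L mol⁻¹)

in all of them: gas phase 2.5 mM (held); catalyst 75 µM; time 30 s

| flask | substrate | remark |
|---|---|---|
| maple | 0.080 M (fed, over 30 s) | the fed solution adds 0.50 times the starting volume |
| birch | 0.25 M (fed, over 30 s) | the fed solution adds 0.50 times the starting volume |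
| alder | 0.60 M (fed, over 30 s) | the fed solution adds 0.50 times the starting volume |
| oak | 2.0 M (fed, over 30 s) | the fed solution adds 0.50 times the starting volume |

- percentages count the substrate that a species holds: one idle adduct counts as two
- target is meant together with its idle adduct
- every charge counts on the volume at the start, and the solution that is fed holds the whole dose
- at the start none of the gas is dissolved
- in an amount of target, one idle adduct counts as one target
- "hardly changes" means that all values lie within two and a half points (for a concentration: within two and a half percent of the largest)
- run time (maple): 30 s

* amount of target at the end, in percent of the substrate charged for maple, birch, alder, oak, in this order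
* how that number moves from the first to the last of them (rises all the way / rises, then falls / falls, then rises / hardly changes / falls all the way)

You feed substrate into a stirred liquid under a held gas phase, and the catalyst joins substrate and dissolved gas into target. The bench rule for such a flask is to count what crosses, taking the crossing as the rate-limiting step. With none dissolved, each litre of liquid takes in 1.00 mM s⁻¹, and over 30 s the liquid averages 1.25 times the starting volume. Set against the charge, this gives a ceiling of 46.9% of the charge for maple, 15.0% for birch, 6.25% for alder and 1.88% for oak.

The rule takes every crossing molecule as used, so follow one molecule of dissolved gas to its fork. It can react with substrate on the catalyst, or it can slip back to the gas phase. Reckon the reaction's rate constant halfway through the feed, with half the dose in, nothing yet spent, and substrate and catalyst both thinned by the larger volume. For maple this gives 1.34 s⁻¹, against 0.40 s⁻¹ for slipping back. The molecule's capture chance, its rate of reacting over the sum of both rates, is then 77.1%.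

Reckoned the same way, the chance for oak is 98.8%. Ceiling times chance is my reckoning: 36.1% for maple, 13.7% for birch, 6.01% for alder and 1.85% for oak. Along the row, then, my reckoned fraction: falls all the way. The border of the bench rule lies where reacting and slipping back run level, at a ratio of 1. Maple stands nearest it, at 3.35, while oak stands at 84.0. My maple figure is shaky, since its ceiling is about half of the charge and I subtracted no spent substrate.

The forecast gives 29.5%, 12.6%, 5.8% and 1.83%, and its shape is falls all the way: “the percentage falls throughout”. Its maple figure stands lower than mine.

The simulation gives 30.0%, 12.9%, 5.86% and 1.84%, so the fraction falls all the way. In maple at 17.4 s, the half-life of dissolved gas by reaction stood at 0.75 s. Turned into a rate constant and set against 0.40 s⁻¹, this gives a capture chance of 69.8%, lower than the 77.1% reckoned. On maple's ceiling of 46.9%, that chance gives 32.7% of the charge, against 30.0% of target in the flask.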